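**Retrosynthetic overview**
- Target ⇐ 8α,9α-epoxy-10-ketone (C10 reduction last) ⇐ 6α-hydroxy enone (epoxidation, then C6 anisoylation) ⇐ 2β-acetoxy-4β-hydroxy-dauc-8-ene-6,10-dione (C4-OH-directed C6 reduction).
- The C6 and C10 carbonyls are two masked aryl methyl ethers. The angular C1 methyl comes from a hydroxyl-directed cyclopropanation of the C1=C10 enol ether followed by acid opening. The C4 carbinol comes from isopropyl addition to the ring ketone.
- Key step: an aryl diazoketone gives the bicyclo[5.3.0]decatrienone by intramolecular Buchner reaction. The cyclopentanone (with a transient cyclopropane) closes first, the seven-membered ring follows at once by norcaradiene opening, and the epoxide ring is made last.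
- Diazoketone ⇐ 3,5-dimethoxytoluene + DMF + an allyl unit. The benzylic carbinol C2 (asymmetric allylation) is the single reagent-controlled stereocentre and relays to C5, C4, C1, C6, C8/C9 and C10.

Assumption: bicyclic compounds are numbered as in daucane (C1 and C5 ring fusion, C2–C4 five-membered ring, C6–C10 seven-membered ring, methyl on C1 and C8, isopropyl on C4); β is the face of the C1 methyl of the target, α the opposite face.

**Step 1**
Reactants: 1 3,5-dimethoxytoluene
Product: 3 2,6-dimethoxy-4-methylbenzaldehyde, via 2,6-dimethoxy-4-methylphenyllithium 2 (not isolated)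
Conditions: n-BuLi, TMEDA, THF, 0 °C to rt; DMF, −78 °C to rt; aq. NH4Cl
Reagents that add atoms: N,N-dimethylformamide, CN(C)C=O
Why: Directed ortho-metalation deprotonates only the position flanked by the two methoxy groups and DMF formylates the aryllithium, so no stereocentre is involved.

**Step 2**
Reactants: 3 2,6-dimethoxy-4-methylbenzaldehyde; 4 allyltributylstannane
Product: 5 (R)-1-(2,6-dimethoxy-4-methylphenyl)but-3-en-1-ol
Conditions: (R)-BINOL (10 mol %), Ti(OiPr)4 (10 mol %), 4 Å MS, CH2Cl2, −20 °C; aq. NaHCO3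
Reagents that add atoms: none
Why: Keck asymmetric allylation, in which the (R)-BINOL titanium Lewis acid steers the allyl group from tin onto the Re face of the aldehyde and so sets C2 as R, the only reagent-controlled stereocentre of the route.

**Step 3**
Reactants: 5 (R)-1-(2,6-dimethoxy-4-methylphenyl)but-3-en-1-ol
Product: 6 (R)-tert-butyl[1-(2,6-dimethoxy-4-methylphenyl)but-3-enyloxy]dimethylsilane
Conditions: TBSOTf, 2,6-lutidine, CH2Cl2, −78 to 0 °C
Reagents that add atoms: tert-butyldimethylsilyl trifluoromethanesulfonate, CC(C)(C)[Si](C)(C)OS(=O)(=O)C(F)(F)F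
Why: Silylation with the reactive silyl triflate masks the hindered benzylic alcohol (a free OH would undergo O–H insertion in the carbenoid step) and leaves C2 untouched.

**Step 4**
Reactants: 6 (R)-tert-butyl[1-(2,6-dimethoxy-4-methylphenyl)but-3-enyloxy]dimethylsilane
Product: 7 (R)-4-(tert-butyldimethylsilyloxy)-4-(2,6-dimethoxy-4-methylphenyl)butan-2-one
Conditions: PdCl2 (10 mol %), CuCl, O2 (1 atm), DMF/H2O 7:1, rt
Reagents that add atoms: water, O
Why: Tsuji–Wacker oxidation, in which Markovnikov hydroxypalladation of the terminal alkene gives the methyl ketone without touching C2.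

**Step 5**
Reactants: 7 (R)-4-(tert-butyldimethylsilyloxy)-4-(2,6-dimethoxy-4-methylphenyl)butan-2-one
Product: 9 (R)-4-(tert-butyldimethylsilyloxy)-1-diazo-4-(2,6-dimethoxy-4-methylphenyl)butan-2-one, via trifluoroacetyl diketone 8 (not isolated)
Conditions: LiN(SiMe3)2, THF, −78 °C; CF3CO2CH2CF3; then MsN3, Et3N, H2O, MeCN, rt
Reagents that add atoms: methanesulfonyl azide, CS(=O)(=O)N=[N+]=[N-]
Why: Danheiser detrifluoroacetylative diazo transfer, in which kinetic enolisation at the methyl group, trifluoroacetylation to 8 and azide transfer with loss of the trifluoroacetyl group give the terminal diazoketone regioselectively.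

**Step 6**
Reactants: 9 (R)-4-(tert-butyldimethylsilyloxy)-1-diazo-4-(2,6-dimethoxy-4-methylphenyl)butan-2-one
Product: 11 2β-(tert-butyldimethylsilyloxy)-6,10-dimethoxy-8-methyl-5αH-bicyclo[5.3.0]deca-1(10),6,8-trien-4-one, via norcaradiene 10 (not isolated)
Conditions: Rh2(OAc)4 (1 mol %), CH2Cl2, 40 °C, slow addition of 9
Reagents that add atoms: none
Why: Intramolecular Buchner reaction, in which the rhodium carbenoid cyclopropanates the enol-ether-like ipso–ortho bond of the electron-rich arene (both ortho positions are equivalent) to close the cyclopentanone and 6π electrocyclic opening of norcaradiene 10 gives the cycloheptatriene; the benzylic C–H lies in the arene plane and the silyloxy group points away from the carbenoid, which gives the 2,5-trans product (H5 α) expected from the trans preference of 3-substituted azulenones.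

**Step 7**
Reactants: 11 2β-(tert-butyldimethylsilyloxy)-6,10-dimethoxy-8-methyl-5αH-bicyclo[5.3.0]deca-1(10),6,8-trien-4-one; 12 isopropylmagnesium chloride
Product: 13 2β-(tert-butyldimethylsilyloxy)-4α-isopropyl-6,10-dimethoxy-8-methyl-5αH-bicyclo[5.3.0]deca-1(10),6,8-trien-4β-ol
Conditions: CeCl3 (anhydrous), THF, −78 °C; aq. NH4Cl
Reagents that add atoms: none
Why: Organocerium 1,2-addition (Imamoto conditions) outruns enolisation of the acidic C5–H, and the isopropyl group enters from the α face, anti to both the C5–C6 bond and the C2 silyloxy group, which sets C4 with OH β.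

**Step 8**
Reactants: 13 2β-(tert-butyldimethylsilyloxy)-4α-isopropyl-6,10-dimethoxy-8-methyl-5αH-bicyclo[5.3.0]deca-1(10),6,8-trien-4β-ol
Product: 14 4α-isopropyl-6,10-dimethoxy-8-methyl-5αH-bicyclo[5.3.0]deca-1(10),6,8-triene-2β,4β-diol
Conditions: Bu4NF, THF, 0 °C
Reagents that add atoms: none
Why: Fluoride desilylation frees the allylic C2 hydroxyl that directs the next step and changes no stereocentre.

**Step 9**
Reactants: 14 4α-isopropyl-6,10-dimethoxy-8-methyl-5αH-bicyclo[5.3.0]deca-1(10),6,8-triene-2β,4β-diol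
Product: 15 4α-isopropyl-6,10α-dimethoxy-8-methyl-1β,10β-methano-5αH-bicyclo[5.3.0]deca-6,8-diene-2β,4β-diol
Conditions: Et2Zn, CH2I2, CH2Cl2, −10 to 0 °C
Reagents that add atoms: diiodomethane, ICI
Why: Hydroxyl-directed Simmons–Smith (Furukawa) cyclopropanation, in which the zinc alkoxides of the allylic C2–OH and the homoallylic C4–OH deliver CH2 to the β face of the C1=C10 enol ether and so fix C1 with the future methyl carbon β, trans to H5.

**Step 10**
Reactants: 15 4α-isopropyl-6,10α-dimethoxy-8-methyl-1β,10β-methano-5αH-bicyclo[5.3.0]deca-6,8-diene-2β,4β-diol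
Product: 16 2β-acetoxy-4α-isopropyl-6,10α-dimethoxy-8-methyl-1β,10β-methano-5αH-bicyclo[5.3.0]deca-6,8-dien-4β-ol
Conditions: Ac2O, pyridine, DMAP (cat.), CH2Cl2, rt
Reagents that add atoms: acetic anhydride, CC(=O)OC(C)=O
Why: DMAP-catalysed acylation esterifies only the secondary C2 alcohol, the tertiary C4 alcohol being inert, and is done before the hydrolysis so that no enol of the later dione competes.

**Step 11**
Reactants: 16 2β-acetoxy-4α-isopropyl-6,10α-dimethoxy-8-methyl-1β,10β-methano-5αH-bicyclo[5.3.0]deca-6,8-dien-4β-ol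
Product: 17 2β-acetoxy-4β-hydroxy-4α-isopropyl-1β,8-dimethyl-5αH-bicyclo[5.3.0]dec-8-ene-6,10-dione
Conditions: 0.5 M HCl, THF/H2O, 0 °C
Reagents that add atoms: water, O
Why: Acid hydrolysis, in which protonolysis of the methoxycyclopropane at its CH2 carbon (Wenkert-type cyclopropyl ether opening) unveils the angular methyl and the C10 ketone with retention at C1, the C6 enol ether gives the ketone, and the now epimerisable C5 stays in the trans-fused arrangement with C6 anti to the isopropyl group.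

**Step 12**
Reactants: 17 2β-acetoxy-4β-hydroxy-4α-isopropyl-1β,8-dimethyl-5αH-bicyclo[5.3.0]dec-8-ene-6,10-dione
Product: 18 2β-acetoxy-4β,6α-dihydroxy-4α-isopropyl-1β,8-dimethyl-5αH-bicyclo[5.3.0]dec-8-en-10-one
Conditions: Me4NBH(OAc)3, MeCN/AcOH 1:1, −30 °C
Reagents that add atoms: none
Why: Evans–Saksena hydroxyl-directed reduction, in which the borohydride exchanges onto the C4 hydroxyl and delivers hydride to the β face of the C6 ketone only (enone and ester are not reduced), giving the 4,6-anti diol with 6α-OH.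

**Step 13**
Reactants: 18 2β-acetoxy-4β,6α-dihydroxy-4α-isopropyl-1β,8-dimethyl-5αH-bicyclo[5.3.0]dec-8-en-10-one
Product: 19 2β-acetoxy-8α,9α-epoxy-4β,6α-dihydroxy-4α-isopropyl-1β,8β-dimethyl-5αH-bicyclo[5.3.0]decan-10-one
Conditions: t-BuOOH, DBU, CH2Cl2, 0 °C to rt
Reagents that add atoms: tert-butyl hydroperoxide, CC(C)(C)OO
Why: Weitz–Scheffer nucleophilic epoxidation of the β-methyl enone, in which the peroxide anion adds to C8 from the α face, opposite the axial angular methyl and guided by hydrogen bonding to the 6α-hydroxyl, and the enolate closes the cis epoxide that sets C8 and C9 (done before C6 is esterified, so no leaving group sits δ to the enone).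

**Step 14**
Reactants: 19 2β-acetoxy-8α,9α-epoxy-4β,6α-dihydroxy-4α-isopropyl-1β,8β-dimethyl-5αH-bicyclo[5.3.0]decan-10-one; 20 4-methoxybenzoyl chloride
Product: 21 2β-acetoxy-8α,9α-epoxy-4β-hydroxy-4α-isopropyl-6α-(4-methoxybenzoyloxy)-1β,8β-dimethyl-5αH-bicyclo[5.3.0]decan-10-one
Conditions: DMAP, Et3N, CH2Cl2, 0 °C to rt
Reagents that add atoms: none
Why: DMAP-catalysed acylation of the only secondary alcohol (C6), the tertiary C4 alcohol being unreactive, with retention at C6.

**Step 15**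
Reactants: 21 2β-acetoxy-8α,9α-epoxy-4β-hydroxy-4α-isopropyl-6α-(4-methoxybenzoyloxy)-1β,8β-dimethyl-5αH-bicyclo[5.3.0]decan-10-one
Product: 22 2β-acetoxy-8α,9α-epoxy-4β,10β-dihydroxy-4α-isopropyl-6α-(4-methoxybenzoyloxy)-1β,8β-dimethyl-5αH-bicyclo[5.3.0]decane (CNP0371526.1)
Conditions: NaBH4, CeCl3·7H2O, MeOH, −78 °C
Reagents that add atoms: none
Why: Luche-type reduction, in which hydride attacks the neopentyl C10 ketone from the α face, anti to the angular methyl and on the side of the cerium-bound epoxide oxygen, giving the 10β-alcohol trans to the epoxide while esters and epoxide survive.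

**Compound list**
1 | 3,5-dimethoxytoluene | COc1cc(C)cc(OC)c1 | starting material
2 | 2,6-dimethoxy-4-methylphenyllithium | [Li]c1c(OC)cc(C)cc1OC | intermediate
3 | 2,6-dimethoxy-4-methylbenzaldehyde | COc1cc(C)cc(OC)c1C=O | intermediate
4 | allyltributylstannane | C=CC[Sn](CCCC)(CCCC)CCCC | starting material
5 | (R)-1-(2,6-dimethoxy-4-methylphenyl)but-3-en-1-ol | COc1cc(C)cc(OC)c1[C@H](O)CC=C | intermediate
6 | (R)-tert-butyl[1-(2,6-dimethoxy-4-methylphenyl)but-3-enyloxy]dimethylsilane | COc1cc(C)cc(OC)c1[C@H](O[Si](C)(C)C(C)(C)C)CC=C | intermediate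
7 | (R)-4-(tert-butyldimethylsilyloxy)-4-(2,6-dimethoxy-4-methylphenyl)butan-2-one | COc1cc(C)cc(OC)c1[C@H](O[Si](C)(C)C(C)(C)C)CC(C)=O | intermediate
8 | (R)-6-(tert-butyldimethylsilyloxy)-6-(2,6-dimethoxy-4-methylphenyl)-1,1,1-trifluorohexane-2,4-dione | COc1cc(C)cc(OC)c1[C@H](O[Si](C)(C)C(C)(C)C)CC(=O)CC(=O)C(F)(F)F | intermediate
9 | (R)-4-(tert-butyldimethylsilyloxy)-1-diazo-4-(2,6-dimethoxy-4-methylphenyl)butan-2-one | COc1cc(C)cc(OC)c1[C@H](O[Si](C)(C)C(C)(C)C)CC(=O)C=[N+]=[N-] | intermediate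
10 | norcaradiene valence isomer of 11 (cyclopropane C1–C5–C6, dienes C7=C8 and C9=C10, 2β-OTBS, H5 α) | COC1=CC(C)=C[C@]2(OC)[C@H]3C(=O)C[C@@H](O[Si](C)(C)C(C)(C)C)[C@@]123 | intermediate
11 | 2β-(tert-butyldimethylsilyloxy)-6,10-dimethoxy-8-methyl-5αH-bicyclo[5.3.0]deca-1(10),6,8-trien-4-one | COC2=CC(C)=CC(OC)=C3[C@@H]2C(=O)C[C@H]3O[Si](C)(C)C(C)(C)C | intermediate
12 | isopropylmagnesium chloride | CC(C)[Mg]Cl | starting material
13 | 2β-(tert-butyldimethylsilyloxy)-4α-isopropyl-6,10-dimethoxy-8-methyl-5αH-bicyclo[5.3.0]deca-1(10),6,8-trien-4β-ol | COC2=CC(C)=CC(OC)=C3[C@@H]2[C@](O)(C(C)C)C[C@H]3O[Si](C)(C)C(C)(C)C | intermediate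
14 | 4α-isopropyl-6,10-dimethoxy-8-methyl-5αH-bicyclo[5.3.0]deca-1(10),6,8-triene-2β,4β-diol | COC2=CC(C)=CC(OC)=C3[C@@H]2[C@](O)(C(C)C)C[C@H]3O | intermediate
15 | 4α-isopropyl-6,10α-dimethoxy-8-methyl-1β,10β-methano-5αH-bicyclo[5.3.0]deca-6,8-diene-2β,4β-diol | COC2=CC(C)=C[C@]4(OC)C[C@]43[C@@H]2[C@](O)(C(C)C)C[C@H]3O | intermediate
16 | 2β-acetoxy-4α-isopropyl-6,10α-dimethoxy-8-methyl-1β,10β-methano-5αH-bicyclo[5.3.0]deca-6,8-dien-4β-ol | COC2=CC(C)=C[C@]4(OC)C[C@]43[C@@H]2[C@](O)(C(C)C)C[C@H]3OC(C)=O | intermediate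
17 | 2β-acetoxy-4β-hydroxy-4α-isopropyl-1β,8-dimethyl-5αH-bicyclo[5.3.0]dec-8-ene-6,10-dione | O=C2CC(C)=CC(=O)[C@]3(C)[C@@H]2[C@](O)(C(C)C)C[C@H]3OC(C)=O | intermediate
18 | 2β-acetoxy-4β,6α-dihydroxy-4α-isopropyl-1β,8-dimethyl-5αH-bicyclo[5.3.0]dec-8-en-10-one | O[C@H]2CC(C)=CC(=O)[C@]3(C)[C@@H]2[C@](O)(C(C)C)C[C@H]3OC(C)=O | intermediate
19 | 2β-acetoxy-8α,9α-epoxy-4β,6α-dihydroxy-4α-isopropyl-1β,8β-dimethyl-5αH-bicyclo[5.3.0]decan-10-one | O[C@H]2C[C@@]3(C)O[C@H]3C(=O)[C@]3(C)[C@@H]2[C@](O)(C(C)C)C[C@H]3OC(C)=O | intermediate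
20 | 4-methoxybenzoyl chloride | COc1ccc(C(Cl)=O)cc1 | starting material
21 | 2β-acetoxy-8α,9α-epoxy-4β-hydroxy-4α-isopropyl-6α-(4-methoxybenzoyloxy)-1β,8β-dimethyl-5αH-bicyclo[5.3.0]decan-10-one | COc1ccc(C(=O)O[C@H]2C[C@@]3(C)O[C@H]3C(=O)[C@]3(C)[C@@H]2[C@](O)(C(C)C)C[C@H]3OC(C)=O)cc1 | intermediate
22 | CNP0371526.1: 2β-acetoxy-8α,9α-epoxy-4β,10β-dihydroxy-4α-isopropyl-6α-(4-methoxybenzoyloxy)-1β,8β-dimethyl-5αH-bicyclo[5.3.0]decane, (1S,2R,4R,5S,6S,8R,9S,10R) in daucane numbering | COc1ccc(C(=O)O[C@H]2C[C@@]3(C)O[C@H]3[C@H](O)[C@]3(C)[C@@H]2[C@](O)(C(C)C)C[C@H]3OC(C)=O)cc1 | target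

**Totals**
Total step count: 15. Longest linear sequence: 15 steps (1 to 22); 4, 12 and 20 are bought and enter in single steps.

**Steps most likely to fail, with fallbacks**

Step 6 (Buchner reaction onto a methoxy-bearing ortho carbon). The carbenoid must add across an ipso–ortho bond whose ortho carbon is substituted, and the trienone 11 is sensitive to acid and base. The fallback makes the same carbene without a diazo compound and with a more electrophilic metal, so that stepwise ipso attack is helped by the two ortho donors. It sets out from 6: Lemieux–Johnson cleavage (OsO4 cat., NaIO4, 2,6-lutidine, dioxane/H2O) gives (R)-3-(tert-butyldimethylsilyloxy)-3-(2,6-dimethoxy-4-methylphenyl)propanal F1. Ohira–Bestmann homologation (dimethyl 1-diazo-2-oxopropylphosphonate, K2CO3, MeOH) gives (R)-tert-butyl[1-(2,6-dimethoxy-4-methylphenyl)but-3-ynyloxy]dimethylsilane F2. Oxidation of F2 at the internal alkyne carbon with 8-methylquinoline N-oxide under Ph3PAuNTf2 catalysis gives the α-oxo gold carbene, which undergoes arene cyclopropanation and ring opening. The route is rejoined at 11.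

Step 9 (chemoselective cyclopropanation). The C6=C7 enol ether is less hindered than the tetrasubstituted C1=C10 bond, and the C4 hydroxyl can direct the zinc carbenoid to it. The fallback changes the order so that only one directing group is present. It sets out from 11: desilylation (HF·pyridine, THF, 0 °C) gives 2β-hydroxy-6,10-dimethoxy-8-methyl-5αH-bicyclo[5.3.0]deca-1(10),6,8-trien-4-one F3. Cyclopropanation (Et2Zn, CH2I2), now directed by the allylic C2 hydroxyl alone and with C6=C7 deactivated by the neighbouring acyl-bearing carbon, gives 2β-hydroxy-6,10α-dimethoxy-8-methyl-1β,10β-methano-5αH-bicyclo[5.3.0]deca-6,8-dien-4-one F4. Addition of iPrMgCl/CeCl3 to F4 from the α face rejoins the route at 15.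

Step 13 (face selectivity of the enone epoxidation). The ring fold of the cycloheptenone may not favour α attack. The fallback replaces nucleophilic epoxidation by an electrophilic one on a rigid bridged ketal. It sets out from 18: MeOH, HC(OMe)3 and PPTS convert the γ-hydroxy enone into the bridged methyl ketal 2β-acetoxy-6α,10α-epoxy-10β-methoxy-4α-isopropyl-1β,8-dimethyl-5αH-bicyclo[5.3.0]dec-8-en-4β-ol F5, an 8-oxabicyclo[3.2.1]oct-2-ene. m-CPBA/NaHCO3 attacks the exo face on the side of the one-atom oxygen bridge, which is α, and gives 2β-acetoxy-6α,10α:8α,9α-diepoxy-10β-methoxy-4α-isopropyl-1β,8β-dimethyl-5αH-bicyclo[5.3.0]decan-4β-ol F6. Mild ketal hydrolysis (PPTS, wet acetone) rejoins the route at 19.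

**Further compounds**
F1 | step 6 | (R)-3-(tert-butyldimethylsilyloxy)-3-(2,6-dimethoxy-4-methylphenyl)propanal | COc1cc(C)cc(OC)c1[C@H](O[Si](C)(C)C(C)(C)C)CC=O
F2 | step 6 | (R)-tert-butyl[1-(2,6-dimethoxy-4-methylphenyl)but-3-ynyloxy]dimethylsilane | COc1cc(C)cc(OC)c1[C@H](O[Si](C)(C)C(C)(C)C)CC#C
F3 | step 9 | 2β-hydroxy-6,10-dimethoxy-8-methyl-5αH-bicyclo[5.3.0]deca-1(10),6,8-trien-4-one | COC2=CC(C)=CC(OC)=C3[C@@H]2C(=O)C[C@H]3O
F4 | step 9 | 2β-hydroxy-6,10α-dimethoxy-8-methyl-1β,10β-methano-5αH-bicyclo[5.3.0]deca-6,8-dien-4-one | COC2=CC(C)=C[C@]4(OC)C[C@]43[C@@H]2C(=O)C[C@H]3O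
F5 | step 13 | 2β-acetoxy-6α,10α-epoxy-10β-methoxy-4α-isopropyl-1β,8-dimethyl-5αH-bicyclo[5.3.0]dec-8-en-4β-ol | O4[C@H]2CC(C)=C[C@]4(OC)[C@]3(C)[C@@H]2[C@](O)(C(C)C)C[C@H]3OC(C)=O
F6 | step 13 | 2β-acetoxy-6α,10α:8α,9α-diepoxy-10β-methoxy-4α-isopropyl-1β,8β-dimethyl-5αH-bicyclo[5.3.0]decan-4β-ol | O4[C@H]2C[C@@]5(C)O[C@H]5[C@]4(OC)[C@]3(C)[C@@H]2[C@](O)(C(C)C)C[C@H]3OC(C)=O
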